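**Retrosynthetic overview**

- Structural feature: in the coumarin, O1 sits on C8a, the ring A carbon between C4a and the methoxylated C8. Without O1, ring A is a 2,4,5-trimethoxyphenyl group attached through C4a, and its only ortho C–H is the future C8a.
- Last disconnection: the 3'-OH is carried as an isopropyl ether and freed at the end with BCl3.
- Key disconnection: O1–C8a, made by carboxylate-directed, palladium-catalysed oxidative C–H lactonisation of a (Z)-3,3-diarylacrylic acid. This closes the pyranone ring, the only ring formed in the route; rings A and B are bought.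
- The Z acid comes from its methyl ester, made by copper-catalysed syn addition of the ring B arylboronic acid to methyl 3-(2,4,5-trimethoxyphenyl)propiolate. This puts ring A cis to the carboxyl under neutral conditions; an acid-mediated anti-hydroarylation is avoided because a β,β-bis(alkoxyaryl)acrylate can lose its geometry by protonation at C2.
- The alkynoate comes from 2,4,5-trimethoxybenzaldehyde (Corey–Fuchs sequence); the boronic acid comes from 5-bromo-2-methoxyphenol (isopropylation, bromine–lithium exchange, borylation).

Key step: step 7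

Remark: the target has no stereocentre; the only stereochemical element of the route is the Z alkene of the diarylacrylate ester and acid, set in step 5 and consumed in step 7.

**Route**

Step 1
Reactants: 1 2,4,5-trimethoxybenzaldehyde
Product: 2 1-(2,2-dibromoethenyl)-2,4,5-trimethoxybenzene
Conditions: CBr4 (2 equiv), PPh3 (4 equiv), CH2Cl2, 0 °C
Reagents that add atoms: carbon tetrabromide, BrC(Br)(Br)Br
Why: First stage of the Corey–Fuchs sequence (Ramirez dibromoolefination), in which the ylide Ph3P=CBr2 formed from CBr4 and PPh3 olefinates the aldehyde in a Wittig reaction that leaves aryl methyl ethers untouched.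

Step 2
Reactants: 2 1-(2,2-dibromoethenyl)-2,4,5-trimethoxybenzene
Product: 4 methyl 3-(2,4,5-trimethoxyphenyl)prop-2-ynoate, via lithium arylacetylide 3 (not isolated)
Conditions: n-BuLi (2.1 equiv), THF, −78 °C; then ClCO2Me, −78 °C to 0 °C
Reagents that add atoms: methyl chloroformate, COC(=O)Cl
Why: Second stage of the Corey–Fuchs sequence, in which n-BuLi converts the dibromoalkene by elimination and bromine–lithium exchange into the lithium acetylide, which is C-acylated by the chloroformate at low temperature.

Step 3
Reactants: 5 5-bromo-2-methoxyphenol; 6 2-bromopropane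
Product: 7 4-bromo-1-methoxy-2-(propan-2-yloxy)benzene
Conditions: K2CO3, DMF, 60 °C
Reagents that add atoms: none
Why: Williamson etherification, in which the phenoxide formed with K2CO3 in DMF displaces bromide from the secondary halide by SN2 while the aryl bromide and the methyl ether stay intact.

Step 4
Reactants: 7 4-bromo-1-methoxy-2-(propan-2-yloxy)benzene
Product: 10 [4-methoxy-3-(propan-2-yloxy)phenyl]boronic acid, via aryllithium 8 (not isolated), via lithium aryltriisopropoxyborate 9 (not isolated)
Conditions: n-BuLi, THF, −78 °C; B(OiPr)3, −78 °C to rt; 1 M aq. HCl, 0 °C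
Reagents that add atoms: triisopropyl borate, CC(C)OB(OC(C)C)OC(C)C; water, O
Why: Bromine–lithium exchange followed by electrophilic borylation, in which exchange at −78 °C outruns ortho-lithiation, the aryllithium adds to the borate ester to give an ate complex, and cold dilute acid hydrolyses it to the boronic acid without touching the isopropyl ether.

Step 5
Reactants: 4 methyl 3-(2,4,5-trimethoxyphenyl)prop-2-ynoate; 10 [4-methoxy-3-(propan-2-yloxy)phenyl]boronic acid
Product: 11 methyl (2Z)-3-[4-methoxy-3-(propan-2-yloxy)phenyl]-3-(2,4,5-trimethoxyphenyl)prop-2-enoate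
Conditions: CuOAc (5 mol %), 10 (2 equiv), MeOH, rt, N2
Reagents that add atoms: none
Why: Copper-catalysed conjugate hydroarylation of an alkynoate with an arylboronic acid, in which transmetalation gives an arylcopper species of monovalent copper that adds syn across the triple bond with the aryl group at C3, and methanol protonates the alkenylcopper with retention before it can equilibrate through the allenoate, so ring B ends trans and ring A cis to the ester (Z).

Step 6
Reactants: 11 methyl (2Z)-3-[4-methoxy-3-(propan-2-yloxy)phenyl]-3-(2,4,5-trimethoxyphenyl)prop-2-enoate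
Product: 13 (2Z)-3-[4-methoxy-3-(propan-2-yloxy)phenyl]-3-(2,4,5-trimethoxyphenyl)prop-2-enoic acid, via lithium carboxylate 12 (not isolated)
Conditions: LiOH·H2O, THF/MeOH/H2O, 50 °C, dark; then 1 M aq. HCl, 0 °C
Reagents that add atoms: lithium hydroxide, [Li+].[OH-]
Why: Ester saponification by acyl–oxygen cleavage, in which hydroxide does not add to the hindered β,β-diaryl acrylate, so the Z geometry should be kept, and brief cold acidification only protonates the carboxylate.

Step 7
Reactants: 13 (2Z)-3-[4-methoxy-3-(propan-2-yloxy)phenyl]-3-(2,4,5-trimethoxyphenyl)prop-2-enoic acid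
Product: 14 5,7,8-trimethoxy-4-[4-methoxy-3-(propan-2-yloxy)phenyl]-2H-chromen-2-one
Conditions: Pd(OAc)2 (10 mol %), N-acetylglycine (30 mol %), PhI(OAc)2 (2 equiv), KOAc (2 equiv), t-BuOH, 100 °C, dark
Reagents that add atoms: none
Why: The potassium carboxylate of 13 binds divalent palladium and, helped by acetate or the N-acetylglycine ligand, cleaves the C8a–H bond of ring A by concerted metalation–deprotonation to a seven-membered palladacycle; PhI(OAc)2 oxidises this to a tetravalent palladium species, and C–O reductive elimination forms O1–C8a and returns divalent palladium. The closest known reaction type is the carboxylate-directed oxidative C–H lactonisation of 2-arylbenzoic acids to benzocoumarins and of β-arylacrylic acids to coumarins. The pyranone ring closes by bond formation between the carboxylate oxygen and the arene carbon, the seven-membered palladacycle contracting to the six-membered lactone; no stereocentre is created. Ring A is chosen over ring B because the Z alkene holds the carboxylate beside ring A and out of reach of ring B, and within ring A the second ortho carbon carries a methoxyl and offers no hydrogen for metalation. The step needs the metalation pathway to outrun an arene radical-cation pathway, in which the carboxylate could attack the methoxy-bearing ortho carbon; the non-fluorinated, buffered medium (t-BuOH, KOAc) should keep direct oxidation of the trimethoxyphenyl ring by the iodine reagent slow.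

Step 8
Reactants: 14 5,7,8-trimethoxy-4-[4-methoxy-3-(propan-2-yloxy)phenyl]-2H-chromen-2-one
Product: 16 4-(3-hydroxy-4-methoxyphenyl)-5,7,8-trimethoxy-2H-chromen-2-one, via aryloxydichloroborane 15 (not isolated)
Conditions: BCl3 (1 M in CH2Cl2, 3 equiv), CH2Cl2, −78 °C to 0 °C; then H2O
Reagents that add atoms: none
Why: Lewis-acid ether cleavage, in which BCl3 coordinates the ether oxygen and the secondary isopropyl group leaves as 2-chloropropane far faster than any methyl group, no methoxyl lies next to a carbonyl oxygen where boron chelation would activate it, and water hydrolyses the aryl dichloroborinate to the phenol.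

**Compound list**

1 | 2,4,5-trimethoxybenzaldehyde | O=Cc1cc(OC)c(OC)cc1OC | starting material
2 | 1-(2,2-dibromoethenyl)-2,4,5-trimethoxybenzene | BrC(Br)=Cc1cc(OC)c(OC)cc1OC | intermediate
3 | lithium (2,4,5-trimethoxyphenyl)ethynide | [Li]C#Cc1cc(OC)c(OC)cc1OC | intermediate
4 | methyl 3-(2,4,5-trimethoxyphenyl)prop-2-ynoate | COC(=O)C#Cc1cc(OC)c(OC)cc1OC | intermediate
5 | 5-bromo-2-methoxyphenol | COc1ccc(Br)cc1O | starting material
6 | 2-bromopropane | CC(C)Br | starting material
7 | 4-bromo-1-methoxy-2-(propan-2-yloxy)benzene | COc1ccc(Br)cc1OC(C)C | intermediate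
8 | [4-methoxy-3-(propan-2-yloxy)phenyl]lithium | [Li]c1ccc(OC)c(OC(C)C)c1 | intermediate
9 | lithium [4-methoxy-3-(propan-2-yloxy)phenyl]tri(propan-2-yloxy)borate | [Li+].COc1ccc(cc1OC(C)C)[B-](OC(C)C)(OC(C)C)OC(C)C | intermediate
10 | [4-methoxy-3-(propan-2-yloxy)phenyl]boronic acid | COc1ccc(B(O)O)cc1OC(C)C | intermediate
11 | methyl (2Z)-3-[4-methoxy-3-(propan-2-yloxy)phenyl]-3-(2,4,5-trimethoxyphenyl)prop-2-enoate | COC(=O)/C=C(\c1cc(OC)c(OC)cc1OC)c1ccc(OC)c(OC(C)C)c1 | intermediate
12 | lithium (2Z)-3-[4-methoxy-3-(propan-2-yloxy)phenyl]-3-(2,4,5-trimethoxyphenyl)prop-2-enoate | [Li+].[O-]C(=O)/C=C(\c1cc(OC)c(OC)cc1OC)c1ccc(OC)c(OC(C)C)c1 | intermediate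
13 | (2Z)-3-[4-methoxy-3-(propan-2-yloxy)phenyl]-3-(2,4,5-trimethoxyphenyl)prop-2-enoic acid | OC(=O)/C=C(\c1cc(OC)c(OC)cc1OC)c1ccc(OC)c(OC(C)C)c1 | intermediate
14 | 5,7,8-trimethoxy-4-[4-methoxy-3-(propan-2-yloxy)phenyl]-2H-chromen-2-one | COc1ccc(-c2cc(=O)oc3c(OC)c(OC)cc(OC)c23)cc1OC(C)C | intermediate
15 | dichloro[2-methoxy-5-(5,7,8-trimethoxy-2-oxo-2H-chromen-4-yl)phenoxy]borane | COc1ccc(-c2cc(=O)oc3c(OC)c(OC)cc(OC)c23)cc1OB(Cl)Cl | intermediate
16 | 4-(3-hydroxy-4-methoxyphenyl)-5,7,8-trimethoxy-2H-chromen-2-one (3'-hydroxy-5,7,8,4'-tetramethoxy-4-phenylcoumarin) | COc1ccc(-c2cc(=O)oc3c(OC)c(OC)cc(OC)c23)cc1O | target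

**Step count**

Total: 8 steps. Longest linear sequence: 6 steps (1 → 2 → 4 → 11 → 13 → 14 → 16; the ring B branch 5 → 7 → 10 → 11 and onward is equally long).

**Steps most likely to fail, with fallbacks**

Step 7 (key lactonisation). Three processes could defeat it:
- direct oxidation of the electron-rich ring A by the iodine reagent, giving an arene radical cation that the carboxylate attacks at the methoxy-bearing ortho carbon with loss of methyl, or that goes on to a quinone;
- slow palladation of a C–H flanked by a methoxyl;
- Z-to-E isomerisation at 100 °C, which would bring ring B within reach of the carboxylate.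

In the fallback O1 comes in as a phenol oxygen and the C4–C1' bond is made last. It sets out from boronic acid 10 and comes back at 14. Purchased 1-(2-hydroxy-3,4,6-trimethoxyphenyl)ethan-1-one F1 is condensed with diethyl carbonate (NaH, toluene, reflux; Claisen condensation and lactonisation) to 4-hydroxy-5,7,8-trimethoxy-2H-chromen-2-one F2. Tf2O and Et3N (CH2Cl2, −10 °C) convert this into 5,7,8-trimethoxy-2-oxo-2H-chromen-4-yl trifluoromethanesulfonate F3. Suzuki–Miyaura coupling of F3 with 10 (Pd(PPh3)4, K3PO4, dioxane/H2O, 80 °C) should give 14, which continues with step 8.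

Step 5 (copper-catalysed hydroarylation). Carbocupration of an electron-rich, ortho-substituted alkynoate may be slow, so that protodeboronation of the boronic acid in methanol consumes the aryl donor first, or the alkenylcopper may lose its geometry through the allenoate before protonation. The fallback replaces the aryl nucleophile by an aryl electrophile. It sets out from bromide 7 and alkynoate 4 and comes back at 11. Bromine–lithium exchange on 7 (n-BuLi, THF, −78 °C) and quenching with I2 gives 4-iodo-1-methoxy-2-(propan-2-yloxy)benzene F4. A reductive Heck hydroarylation of 4 with F4 (Pd(OAc)2, HCOOK, DMF, 40 °C) should add the aryl–palladium bond syn across the alkyne with the aryl group at C3. Formate reduction of the alkenylpalladium with retention should then give the same Z ester 11.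

Step 8 (deisopropylation). A ring methyl ether may be lost in competition with the isopropyl group, most likely at the vicinal C7/C8 pair or at the 4'-methoxyl next to the boron-bound oxygen, or cleavage may stay incomplete at low temperature. The fallback uses a benzyl ether and ends with hydrogenolysis in place of a Lewis acid. It sets out from alkynoate 4 and comes back at target 16. The conditions of step 5 with purchased [3-(benzyloxy)-4-methoxyphenyl]boronic acid F5 should give methyl (2Z)-3-[3-(benzyloxy)-4-methoxyphenyl]-3-(2,4,5-trimethoxyphenyl)prop-2-enoate F6. Saponification as in step 6 gives (2Z)-3-[3-(benzyloxy)-4-methoxyphenyl]-3-(2,4,5-trimethoxyphenyl)prop-2-enoic acid F7. Lactonisation as in step 7 gives 4-[3-(benzyloxy)-4-methoxyphenyl]-5,7,8-trimethoxy-2H-chromen-2-one F8. Hydrogenolysis (H2, 1 atm, 10% Pd/C, EtOAc, rt) should cleave the benzyl C–O bond faster than it reduces the conjugated C3=C4 bond and give 16.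

**Further compounds**

F1 | step 7 | 1-(2-hydroxy-3,4,6-trimethoxyphenyl)ethan-1-one | CC(=O)c1c(O)c(OC)c(OC)cc1OC
F2 | step 7 | 4-hydroxy-5,7,8-trimethoxy-2H-chromen-2-one | O=c1cc(O)c2c(OC)cc(OC)c(OC)c2o1
F3 | step 7 | 5,7,8-trimethoxy-2-oxo-2H-chromen-4-yl trifluoromethanesulfonate | O=c1cc(OS(=O)(=O)C(F)(F)F)c2c(OC)cc(OC)c(OC)c2o1
F4 | step 5 | 4-iodo-1-methoxy-2-(propan-2-yloxy)benzene | COc1ccc(I)cc1OC(C)C
F5 | step 8 | [3-(benzyloxy)-4-methoxyphenyl]boronic acid | COc1ccc(B(O)O)cc1OCc1ccccc1
F6 | step 8 | methyl (2Z)-3-[3-(benzyloxy)-4-methoxyphenyl]-3-(2,4,5-trimethoxyphenyl)prop-2-enoate | COC(=O)/C=C(\c1cc(OC)c(OC)cc1OC)c1ccc(OC)c(OCc2ccccc2)c1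
F7 | step 8 | (2Z)-3-[3-(benzyloxy)-4-methoxyphenyl]-3-(2,4,5-trimethoxyphenyl)prop-2-enoic acid | OC(=O)/C=C(\c1cc(OC)c(OC)cc1OC)c1ccc(OC)c(OCc2ccccc2)c1
F8 | step 8 | 4-[3-(benzyloxy)-4-methoxyphenyl]-5,7,8-trimethoxy-2H-chromen-2-one | COc1ccc(-c2cc(=O)oc3c(OC)c(OC)cc(OC)c23)cc1OCc1ccccc1
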